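**Retrosynthetic overview**
- No ring is formed: the benzene ring arrives with 2-phenylethanol and the C18 chain is bought.
- The ester C–O bond is made first, from 3-iodopropanoic acid (1) and 2-phenylethanol (2), giving iodo ester 3.
- Key disconnection: C3–C4 of the acyl chain. 1-Iodooctadecane (4) is the electrophile and zinc homoenolate 5 (a β-carbanion of the propanoate, made from 3) is the reversed-polarity nucleophile, giving target 6.

Assumption: the target has no stereocentre and no stereogenic double bond, so it is achiral and needs no stereocontrol.

**Step 1**
Reactants: 1 3-iodopropanoic acid (1.0 equiv); 2 2-phenylethanol (1.05 equiv)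
Product: 3 2-phenylethyl 3-iodopropanoate
Conditions: TsOH·H2O (5 mol%), toluene, reflux, Dean–Stark, 4 h, dark; wash NaHCO3/Na2S2O3
Reagents that add atoms: none
Why: Fischer esterification driven by azeotropic removal of water, where acidic conditions avoid base-induced loss of HI to the acrylate; no stereocentre is formed.

**Step 2**
Reactants: 3 2-phenylethyl 3-iodopropanoate (1.3 equiv); 4 1-iodooctadecane (1.0 equiv)
Product: 6 2-phenylethyl heneicosanoate, via zinc homoenolate 5 (not isolated)
Conditions: Zn dust (2 equiv, activated by BrCH2CH2Br 4 mol%, TMSCl 3 mol%), THF, 35 °C, 3 h; then 4, Pd2(dba)3 (2 mol%), PCyp3 (8 mol%), N-methylimidazole (1.2 equiv), THF/NMP 2:1, 80 °C, 14 h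
Reagents that add atoms: none
Why: Zinc insertion into the C–I bond gives a chelate-stabilised zinc homoenolate (d3 synthon) that undergoes a Negishi alkyl–alkyl cross-coupling with the octadecylpalladium iodide formed from 4 and zerovalent palladium bearing bulky, electron-rich PCyp3, so that reductive elimination outruns β-hydride elimination; no stereocentre is formed.

**Compound list**
1 | 3-iodopropanoic acid | OC(=O)CCI | starting material
2 | 2-phenylethanol | OCCc1ccccc1 | starting material
3 | 2-phenylethyl 3-iodopropanoate | ICCC(=O)OCCc1ccccc1 | intermediate
4 | 1-iodooctadecane | CCCCCCCCCCCCCCCCCCI | starting material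
5 | [3-oxo-3-(2-phenylethoxy)propyl]zinc iodide (zinc homoenolate, not isolated) | I[Zn]CCC(=O)OCCc1ccccc1 | intermediate
6 | 2-phenylethyl heneicosanoate (phenylethyl n-heneicosanoate, achiral) | CCCCCCCCCCCCCCCCCCCCC(=O)OCCc1ccccc1 | target

**Total step count:** 2
**Longest linear sequence:** 2

**Steps most likely to fail**
The route has only two steps, so the three risks are the two stages of step 2 and then step 1.

1. Step 2, coupling stage. The sp3–sp3 coupling can lose to β-hydride elimination (octadecene, octadecane) or stall because the chelated homoenolate transmetalates slowly. The fallback sets out from 5 and replaces the alkyl electrophile by an acyl one. Zinc homoenolate 5 is acylated with octadecanoyl chloride (CCCCCCCCCCCCCCCCCC(Cl)=O) under Pd(PPh3)4 (5 mol%) in THF at 0 to 25 °C to give 2-phenylethyl 4-oxoheneicosanoate F1. The ketone is converted with 1,2-ethanedithiol and BF3·OEt2 in CH2Cl2 into 2-phenylethyl 3-(2-heptadecyl-1,3-dithiolan-2-yl)propanoate F2. Desulfurisation with Raney Ni in THF/EtOH at 60 °C removes the dithiolane and comes back to the route at 6.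

2. Step 2, zinc insertion stage. Iodo ester 3 can lose HI to give 2-phenylethyl acrylate, or the zinc reagent can be protonated or dimerise. The fallback sets out from 4 and does not make the organozinc from 3 at all. Compound 4 is coupled under the same palladium/PCyp3 conditions with purchased 3-ethoxy-3-oxopropylzinc bromide (Br[Zn]CCC(=O)OCC) to give ethyl heneicosanoate F3. Transesterification of this ester with 2, catalysed by Ti(OEt)4 (5 mol%) in refluxing toluene with ethanol distilled off, comes back to the route at 6.

3. Step 1. The risk is low, but prolonged heating of the β-iodo acid can cause loss of HI or darkening. The fallback sets out from 2 and introduces the iodide last. Compound 2 is acylated with 3-chloropropanoyl chloride (ClCCC(Cl)=O) in CH2Cl2 at 0 °C to room temperature without base, giving 2-phenylethyl 3-chloropropanoate F4. Finkelstein exchange with NaI (3 equiv) in refluxing acetone comes back to the route at 3.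

**Further compounds**
F1 | step 2 | 2-phenylethyl 4-oxoheneicosanoate | CCCCCCCCCCCCCCCCCC(=O)CCC(=O)OCCc1ccccc1
F2 | step 2 | 2-phenylethyl 3-(2-heptadecyl-1,3-dithiolan-2-yl)propanoate | CCCCCCCCCCCCCCCCCC1(SCCS1)CCC(=O)OCCc1ccccc1
F3 | step 2 | ethyl heneicosanoate | CCCCCCCCCCCCCCCCCCCCC(=O)OCC
F4 | step 1 | 2-phenylethyl 3-chloropropanoate | ClCCC(=O)OCCc1ccccc1
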